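## Retrosynthetic overview

1. Target ⇐ debenzylation, desilylation and catalyst-controlled reduction of a 7'-oxo lactone ⇐ S,S-acetal hydrolysis and reductive loss of a menthyloxy group from a 3,4,5-trisubstituted γ-lactone.
2. Key C–C bond: lactone C4–C(dithiane), made by Michael addition of a lithiated 2-aryl-1,3-dithiane to (5R)-5-menthyloxybutenolide; the enolate is benzylated in the same pot (C3–CH2Ar).
3. The aryl dithiane already carries the threo-(S,S) arylglycerol β-aryl ether, whose C–C bond comes from an Evans boron syn-aldol of an N-(aryloxyacetyl)oxazolidinone with O-benzylvanillin.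
4. Building blocks: vanillin, propane-1,3-dithiol, ethyl bromoacetate, (R)-4-benzyloxazolidinone, O-benzylvanillin, 4-benzyloxy-3-methoxybenzyl alcohol, furfural, (−)-menthol.
5. Ring order: butenolide (from furfural) and the temporary dithiane first; the γ-lactone is carried through the Michael step, then opened and re-closed when the menthyloxy group is removed; all arenes are bought.

Assumption: O-metal or O-boron salts that differ from an isolated product only by protonation on work-up are not numbered separately.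

Abbreviations in names: menthyl = (1R,2S,5R)-2-isopropyl-5-methylcyclohexyl; TBS = tert-butyldimethylsilyl; ArG = 4-{[(1S,2S)-1-[4-(benzyloxy)-3-methoxyphenyl]-1,3-bis(TBS-oxy)propan-2-yl]oxy}-3-methoxyphenyl.

## Route

Step 1
Reactants: 1 furfural
Product: 3 5-hydroxyfuran-2(5H)-one (racemic), via furfural 2,5-endoperoxide 2 (not isolated)
Conditions: O2, rose bengal (cat.), hν (visible), MeOH, rt
Reagents that add atoms: oxygen O=O
Why: Schenck-type [4+2] photooxygenation of the furan with singlet oxygen gives the endoperoxide, which methanol fragments with loss of the formyl carbon as methyl formate; no stereocentre needs control.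

Step 2
Reactants: 3 5-hydroxyfuran-2(5H)-one; 4 (−)-menthol
Product: 5 (5R)-5-[(1R,2S,5R)-menthyloxy]furan-2(5H)-one
Conditions: CSA (cat.), toluene, reflux, Dean–Stark; crystallise from petroleum ether (−20 °C); mother liquor re-equilibrated (cat. TsOH) and recrystallised
Reagents that add atoms: none
Why: Acid-catalysed acetalisation gives both C5 epimers, which interconvert under acid, and the (5R)-l-menthyl epimer is the one that crystallises, so crystallisation with re-equilibration sets C5.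

Step 3
Reactants: 6 4-(benzyloxy)-3-methoxybenzyl alcohol
Product: 7 4-(benzyloxy)-3-methoxybenzyl bromide
Conditions: PBr3 (0.4 eq), Et2O, 0 °C; used fresh
Reagents that add atoms: phosphorus tribromide BrP(Br)Br
Why: SN2 bromination of a primary benzylic alcohol via its phosphite ester is fast and clean; no stereocentre.

Step 4
Reactants: 8 vanillin; 9 propane-1,3-dithiol
Product: 10 4-(1,3-dithian-2-yl)-2-methoxyphenol
Conditions: BF3·OEt2 (0.3 eq), CH2Cl2, 0 °C → rt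
Reagents that add atoms: none
Why: Lewis-acid-catalysed dithioacetalisation of an aryl aldehyde tolerates the free phenol and installs the Corey–Seebach acyl-anion precursor.

Step 5
Reactants: 10 4-(1,3-dithian-2-yl)-2-methoxyphenol; 11 ethyl bromoacetate
Product: 12 ethyl [4-(1,3-dithian-2-yl)-2-methoxyphenoxy]acetate
Conditions: K2CO3, acetone, reflux
Reagents that add atoms: none
Why: Williamson ether synthesis (phenoxide SN2 on an α-bromo ester) forms the future C8''–O–aryl bond before any stereocentre exists.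

Step 6
Reactants: 12 ethyl [4-(1,3-dithian-2-yl)-2-methoxyphenoxy]acetate
Product: 13 [4-(1,3-dithian-2-yl)-2-methoxyphenoxy]acetic acid
Conditions: LiOH·H2O, THF/H2O, rt; then 1 M HCl
Reagents that add atoms: lithium hydroxide [Li+].[OH-]
Why: Simple ester saponification; the dithiane is inert to hydroxide.

Step 7
Reactants: 13 [4-(1,3-dithian-2-yl)-2-methoxyphenoxy]acetic acid; 14 (R)-4-benzyl-1,3-oxazolidin-2-one
Product: 16 (R)-4-benzyl-3-{[4-(1,3-dithian-2-yl)-2-methoxyphenoxy]acetyl}-1,3-oxazolidin-2-one, via mixed pivalic anhydride 15 (not isolated)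
Conditions: PivCl, Et3N, THF, −20 °C; then 14, LiCl, −20 °C → rt
Reagents that add atoms: none
Why: N-acylation of the Evans auxiliary through the mixed anhydride (LiCl/Et3N protocol) avoids strong base; the auxiliary stereocentre comes from the chiral pool.

Step 8
Reactants: 16 (R)-4-benzyl-3-{[4-(1,3-dithian-2-yl)-2-methoxyphenoxy]acetyl}-1,3-oxazolidin-2-one; 17 4-(benzyloxy)-3-methoxybenzaldehyde
Product: 19 (R)-4-benzyl-3-{(2R,3S)-3-[4-(benzyloxy)-3-methoxyphenyl]-2-[4-(1,3-dithian-2-yl)-2-methoxyphenoxy]-3-hydroxypropanoyl}-1,3-oxazolidin-2-one, via (Z)-dibutylboron enolate 18 (not isolated)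
Conditions: Bu2BOTf (1.2 eq), iPr2NEt (1.4 eq), CH2Cl2, −78 → 0 °C; 17, −78 → 0 °C; pH 7 buffer/MeOH work-up without peroxide
Reagents that add atoms: none
Why: Evans boron syn-aldol: the (Z)-enolate reacts through a Zimmerman–Traxler chair on the face away from the (R)-benzyl group, giving the (2R,3S)-syn (= threo) adduct that sets both side-chain stereocentres, and the peroxide-free work-up spares the dithiane.

Step 9
Reactants: 19 the syn-aldol imide
Product: 20 (1S,2S)-1-[4-(benzyloxy)-3-methoxyphenyl]-2-[4-(1,3-dithian-2-yl)-2-methoxyphenoxy]propane-1,3-diol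
Conditions: LiBH4, THF, MeOH (1.5 eq), 0 °C
Reagents that add atoms: none
Why: Reductive cleavage of the N-acyl oxazolidinone gives the primary alcohol without touching either stereocentre and returns the auxiliary.

Step 10
Reactants: 20 the threo diol
Product: 21 2-(ArG)-1,3-dithiane (bis-TBS ether of 20)
Conditions: TBSOTf (2.6 eq), 2,6-lutidine, CH2Cl2, −78 → 0 °C
Reagents that add atoms: tert-butyldimethylsilyl triflate CC(C)(C)[Si](C)(C)OS(=O)(=O)C(F)(F)F
Why: Silyl ether formation with the triflate covers both the primary and the hindered benzylic hydroxyl with groups that survive BuLi, KOH/NaBH4, Hg(II) and borane.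

Step 11
Reactants: 21 2-(ArG)-1,3-dithiane; 5 (5R)-5-menthyloxyfuran-2(5H)-one; 7 4-(benzyloxy)-3-methoxybenzyl bromide
Product: 24 (3R,4R,5R)-3-[4-(benzyloxy)-3-methoxybenzyl]-4-[2-(ArG)-1,3-dithian-2-yl]-5-[(1R,2S,5R)-menthyloxy]dihydrofuran-2(3H)-one, via 2-lithio-1,3-dithiane 22 (not isolated), via lithium lactone enolate 23 (not isolated)
Conditions: n-BuLi (1.05 eq), THF, −78 → −30 °C; 5, −78 °C; then 7, DMPU, −78 → −20 °C
Reagents that add atoms: none
Why: Tandem Michael addition–enolate alkylation: the lithiated dithiane adds 1,4 anti to the menthyloxy group (sets C4 = R) and the enolate is benzylated anti to the new bulky C4 substituent (sets C3 = R, trans).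

Step 12
Reactants: 24 the menthyloxy lactone
Product: 27 (3R,4R)-3-[4-(benzyloxy)-3-methoxybenzyl]-4-[2-(ArG)-1,3-dithian-2-yl]dihydrofuran-2(3H)-one, via potassium formyl carboxylate 25 (not isolated), via potassium hydroxy carboxylate 26 (not isolated)
Conditions: KOH, NaBH4, EtOH/THF/H2O, 0 °C → rt; then cold 1 M HCl to pH 3, CH2Cl2, rt
Reagents that add atoms: none
Why: Hydroxide opens the pseudo-ester to the carboxylate aldehyde with loss of menthol, borohydride reduces the aldehyde as it forms, and acidification relactonises, so the acetal carbon becomes the lactone OCH2 while C3 and C4 are untouched.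

Step 13
Reactants: 27 the dithiane lactone
Product: 28 (3R,4R)-3-[4-(benzyloxy)-3-methoxybenzyl]-4-[(ArG)carbonyl]dihydrofuran-2(3H)-one
Conditions: Hg(ClO4)2·3H2O, CaCO3, THF/H2O, 0 °C
Reagents that add atoms: water O
Why: Hg(II)-assisted hydrolysis of the S,S-acetal unmasks the aryl ketone under buffered conditions that leave silyl ethers, benzyl ethers and the thermodynamically preferred trans-lactone intact.

Step 14
Reactants: 28 the keto lactone
Product: 29 (3R,4R)-3-[4-(benzyloxy)-3-methoxybenzyl]-4-[(R)-hydroxy(ArG)methyl]dihydrofuran-2(3H)-one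
Conditions: Me-CBS (0.5 eq; the antipode that gives the (R)-carbinol), BH3·SMe2, THF, −20 °C; MeOH quench
Reagents that add atoms: none
Why: Corey–Bakshi–Shibata reduction: the oxazaborolidine treats the aryl group as the large substituent and the chosen enantiomer delivers hydride to give the (R)-carbinol under catalyst control, the substrate's own facial bias being expected to be weak.

Step 15
Reactants: 29 the bis-TBS carbinol
Product: 30 (3R,4R)-3-[4-(benzyloxy)-3-methoxybenzyl]-4-[(R)-hydroxy(4-{[(1S,2S)-1-[4-(benzyloxy)-3-methoxyphenyl]-1,3-dihydroxypropan-2-yl]oxy}-3-methoxyphenyl)methyl]dihydrofuran-2(3H)-one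
Conditions: TBAF, AcOH (1:1), THF, 0 °C → rt
Reagents that add atoms: none
Why: Fluoride-mediated desilylation buffered with acetic acid removes both TBS ethers without lactone translactonisation or benzylic ionisation.

Step 16
Reactants: 30 the dibenzyl ether
Product: 31 (3R,4R)-4-[(R)-(4-{[(1S,2S)-1,3-dihydroxy-1-(4-hydroxy-3-methoxyphenyl)propan-2-yl]oxy}-3-methoxyphenyl)(hydroxy)methyl]-3-(4-hydroxy-3-methoxybenzyl)dihydrofuran-2(3H)-one (CNP0233652.1)
Conditions: H2 (1 atm), 10% Pd/C, EtOAc/EtOH, rt; stop at full conversion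
Reagents that add atoms: none
Why: Catalytic hydrogenolysis of the two aryl benzyl ethers is much faster than C–O hydrogenolysis of the secondary benzylic alcohols under neutral conditions at 1 atm.

## Compound list

1 | furfural | O=Cc1ccco1 | starting material
2 | furfural 2,5-endoperoxide (2,3,7-trioxabicyclo[2.2.1]hept-5-ene-1-carbaldehyde, racemic) | O=CC12OOC(O1)C=C2 | intermediate (not isolated)
3 | 5-hydroxyfuran-2(5H)-one (racemic) | O=C1C=CC(O)O1 | intermediate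
4 | (−)-menthol, (1R,2S,5R)-2-isopropyl-5-methylcyclohexanol | CC(C)[C@@H]1CC[C@@H](C)C[C@H]1O | starting material
5 | (5R)-5-[(1R,2S,5R)-menthyloxy]furan-2(5H)-one | O=C1C=C[C@H](O[C@@H]2C[C@H](C)CC[C@H]2C(C)C)O1 | intermediate
6 | 4-(benzyloxy)-3-methoxybenzyl alcohol | COc1cc(CO)ccc1OCc1ccccc1 | starting material
7 | 4-(benzyloxy)-3-methoxybenzyl bromide | COc1cc(CBr)ccc1OCc1ccccc1 | intermediate
8 | vanillin | COc1cc(C=O)ccc1O | starting material
9 | propane-1,3-dithiol | SCCCS | starting material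
10 | 4-(1,3-dithian-2-yl)-2-methoxyphenol | COc1cc(C2SCCCS2)ccc1O | intermediate
11 | ethyl bromoacetate | CCOC(=O)CBr | starting material
12 | ethyl [4-(1,3-dithian-2-yl)-2-methoxyphenoxy]acetate | CCOC(=O)COc1ccc(C2SCCCS2)cc1OC | intermediate
13 | [4-(1,3-dithian-2-yl)-2-methoxyphenoxy]acetic acid | OC(=O)COc1ccc(C2SCCCS2)cc1OC | intermediate
14 | (R)-4-benzyl-1,3-oxazolidin-2-one | O=C1N[C@H](Cc2ccccc2)CO1 | starting material
15 | mixed anhydride of 13 with pivalic acid | CC(C)(C)C(=O)OC(=O)COc1ccc(C2SCCCS2)cc1OC | intermediate (not isolated)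
16 | (R)-4-benzyl-3-{[4-(1,3-dithian-2-yl)-2-methoxyphenoxy]acetyl}-1,3-oxazolidin-2-one | O=C(COc1ccc(C2SCCCS2)cc1OC)N1[C@H](Cc2ccccc2)COC1=O | intermediate
17 | 4-(benzyloxy)-3-methoxybenzaldehyde (O-benzylvanillin) | COc1cc(C=O)ccc1OCc1ccccc1 | starting material
18 | (Z)-dibutylboron enolate of 16 | CCCCB(CCCC)O/C(=C\Oc1ccc(C2SCCCS2)cc1OC)N1[C@H](Cc2ccccc2)COC1=O | intermediate (not isolated)
19 | (R)-4-benzyl-3-{(2R,3S)-3-[4-(benzyloxy)-3-methoxyphenyl]-2-[4-(1,3-dithian-2-yl)-2-methoxyphenoxy]-3-hydroxypropanoyl}-1,3-oxazolidin-2-one | COc1cc(C2SCCCS2)ccc1O[C@@H](C(=O)N1[C@H](Cc2ccccc2)COC1=O)[C@@H](O)c1ccc(OCc2ccccc2)c(OC)c1 | intermediate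
20 | (1S,2S)-1-[4-(benzyloxy)-3-methoxyphenyl]-2-[4-(1,3-dithian-2-yl)-2-methoxyphenoxy]propane-1,3-diol | COc1cc(C2SCCCS2)ccc1O[C@@H](CO)[C@@H](O)c1ccc(OCc2ccccc2)c(OC)c1 | intermediate
21 | 2-(ArG)-1,3-dithiane, the 1,3-bis-TBS ether of 20 | COc1cc(C2SCCCS2)ccc1O[C@@H](CO[Si](C)(C)C(C)(C)C)[C@@H](O[Si](C)(C)C(C)(C)C)c1ccc(OCc2ccccc2)c(OC)c1 | intermediate
22 | 2-lithio derivative of 21 | COc1cc(C2([Li])SCCCS2)ccc1O[C@@H](CO[Si](C)(C)C(C)(C)C)[C@@H](O[Si](C)(C)C(C)(C)C)c1ccc(OCc2ccccc2)c(OC)c1 | intermediate (not isolated)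
23 | lithium (4R,5R)-4-[2-(ArG)-1,3-dithian-2-yl]-5-(menthyloxy)-4,5-dihydrofuran-2-olate | [Li]OC1=C[C@@H](C2(SCCCS2)c2ccc(O[C@@H](CO[Si](C)(C)C(C)(C)C)[C@@H](O[Si](C)(C)C(C)(C)C)c3ccc(OCc4ccccc4)c(OC)c3)c(OC)c2)[C@H](O[C@@H]2C[C@H](C)CC[C@H]2C(C)C)O1 | intermediate (not isolated)
24 | (3R,4R,5R)-3-[4-(benzyloxy)-3-methoxybenzyl]-4-[2-(ArG)-1,3-dithian-2-yl]-5-[(1R,2S,5R)-menthyloxy]dihydrofuran-2(3H)-one | COc1cc(C[C@H]2C(=O)O[C@@H](O[C@@H]3C[C@H](C)CC[C@H]3C(C)C)[C@@H]2C2(SCCCS2)c2ccc(O[C@@H](CO[Si](C)(C)C(C)(C)C)[C@@H](O[Si](C)(C)C(C)(C)C)c3ccc(OCc4ccccc4)c(OC)c3)c(OC)c2)ccc1OCc1ccccc1 | intermediate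
25 | potassium (2R,3R)-2-[4-(benzyloxy)-3-methoxybenzyl]-3-[2-(ArG)-1,3-dithian-2-yl]-4-oxobutanoate | COc1cc(C[C@@H](C(=O)[O-])[C@H](C=O)C2(SCCCS2)c2ccc(O[C@@H](CO[Si](C)(C)C(C)(C)C)[C@@H](O[Si](C)(C)C(C)(C)C)c3ccc(OCc4ccccc4)c(OC)c3)c(OC)c2)ccc1OCc1ccccc1.[K+] | intermediate (not isolated)
26 | potassium (2R,3R)-2-[4-(benzyloxy)-3-methoxybenzyl]-3-[2-(ArG)-1,3-dithian-2-yl]-4-hydroxybutanoate | COc1cc(C[C@@H](C(=O)[O-])[C@H](CO)C2(SCCCS2)c2ccc(O[C@@H](CO[Si](C)(C)C(C)(C)C)[C@@H](O[Si](C)(C)C(C)(C)C)c3ccc(OCc4ccccc4)c(OC)c3)c(OC)c2)ccc1OCc1ccccc1.[K+] | intermediate (not isolated)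
27 | (3R,4R)-3-[4-(benzyloxy)-3-methoxybenzyl]-4-[2-(ArG)-1,3-dithian-2-yl]dihydrofuran-2(3H)-one | COc1cc(C[C@H]2C(=O)OC[C@@H]2C2(SCCCS2)c2ccc(O[C@@H](CO[Si](C)(C)C(C)(C)C)[C@@H](O[Si](C)(C)C(C)(C)C)c3ccc(OCc4ccccc4)c(OC)c3)c(OC)c2)ccc1OCc1ccccc1 | intermediate
28 | (3R,4R)-3-[4-(benzyloxy)-3-methoxybenzyl]-4-[(ArG)carbonyl]dihydrofuran-2(3H)-one | COc1cc(C[C@H]2C(=O)OC[C@@H]2C(=O)c2ccc(O[C@@H](CO[Si](C)(C)C(C)(C)C)[C@@H](O[Si](C)(C)C(C)(C)C)c3ccc(OCc4ccccc4)c(OC)c3)c(OC)c2)ccc1OCc1ccccc1 | intermediate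
29 | (3R,4R)-3-[4-(benzyloxy)-3-methoxybenzyl]-4-[(R)-hydroxy(ArG)methyl]dihydrofuran-2(3H)-one | COc1cc(C[C@H]2C(=O)OC[C@@H]2[C@@H](O)c2ccc(O[C@@H](CO[Si](C)(C)C(C)(C)C)[C@@H](O[Si](C)(C)C(C)(C)C)c3ccc(OCc4ccccc4)c(OC)c3)c(OC)c2)ccc1OCc1ccccc1 | intermediate
30 | (3R,4R)-3-[4-(benzyloxy)-3-methoxybenzyl]-4-[(R)-hydroxy(4-{[(1S,2S)-1-[4-(benzyloxy)-3-methoxyphenyl]-1,3-dihydroxypropan-2-yl]oxy}-3-methoxyphenyl)methyl]dihydrofuran-2(3H)-one | COc1cc(C[C@H]2C(=O)OC[C@@H]2[C@@H](O)c2ccc(O[C@@H](CO)[C@@H](O)c3ccc(OCc4ccccc4)c(OC)c3)c(OC)c2)ccc1OCc1ccccc1 | intermediate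
31 | (3R,4R)-4-[(R)-(4-{[(1S,2S)-1,3-dihydroxy-1-(4-hydroxy-3-methoxyphenyl)propan-2-yl]oxy}-3-methoxyphenyl)(hydroxy)methyl]-3-(4-hydroxy-3-methoxybenzyl)dihydrofuran-2(3H)-one (CNP0233652.1) | COc1cc(C[C@H]2C(=O)OC[C@@H]2[C@@H](O)c2ccc(O[C@@H](CO)[C@@H](O)c3ccc(O)c(OC)c3)c(OC)c2)ccc1O | target

## Step count and risks

Total steps: 16. Longest linear sequence: 13 steps (vanillin 8 → 31, steps 4–16). The butenolide branch (steps 1–2) and the bromide branch (step 3) join at step 11.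

Steps most likely to fail:

Step 11 (tandem Michael addition–benzylation with a large dithiane). The likely weak point is alkylation of the hindered enolate 23 by bromide 7. The fallback sets out from 21, 5 and 17 and returns at 24. Lithiate 21 and add 5 as before, but trap enolate 23 at −78 °C with aldehyde 17, a far more reactive electrophile, to give the 3-(α-hydroxybenzyl) lactone F1 as a mixture of carbinol epimers. Dehydrate with MsCl/Et3N then DBU to the 3-benzylidene lactone F2. Reduce the exocyclic alkene by 1,4-hydride addition (L-Selectride, THF, −78 °C, or Stryker's reagent) and equilibrate C3 with DBU to the thermodynamically preferred 3,4-trans isomer, which is 24.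

Step 14 (configuration of the new carbinol). If the CBS reduction does not give a useful ratio, the fallback sets out from 28 and returns at 29. Reduce 28 under substrate control (L-Selectride, THF, −78 °C). If the major product is already 29, use it. If it is the (S)-carbinol epimer F3, invert it by Mitsunobu reaction with 4-nitrobenzoic acid (PPh3, DIAD, THF, 0 °C) to the (R)-4-nitrobenzoate F4, then cleave the ester with K2CO3/MeOH at 0 °C to give 29.

Step 16 (hydrogenolysis next to two activated benzylic alcohols). If benzylic C–O cleavage competes, the fallback sets out from 28 and returns at 31. Hydrogenolyse the benzyl ethers at the ketone stage, where no free benzylic alcohol is present (H2, Pd/C, EtOAc), to give the bis-phenol ketone F5. Silylate both phenols (TBSCl, imidazole, DMF) to the tetrakis-TBS ketone F6. Reduce with Me-CBS/BH3·SMe2, using the catalyst enantiomer that gives the tetrakis-TBS (R)-carbinol F7. Remove all four silyl groups with TBAF/AcOH in THF to give 31 directly.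

Further compounds

F1 | step 11 | (3S,4R,5R)-3-{[4-(benzyloxy)-3-methoxyphenyl](hydroxy)methyl}-4-[2-(ArG)-1,3-dithian-2-yl]-5-[(1R,2S,5R)-menthyloxy]dihydrofuran-2(3H)-one (carbinol epimers) | COc1cc(C(O)[C@H]2C(=O)O[C@@H](O[C@@H]3C[C@H](C)CC[C@H]3C(C)C)[C@@H]2C2(SCCCS2)c2ccc(O[C@@H](CO[Si](C)(C)C(C)(C)C)[C@@H](O[Si](C)(C)C(C)(C)C)c3ccc(OCc4ccccc4)c(OC)c3)c(OC)c2)ccc1OCc1ccccc1
F2 | step 11 | (4R,5R,E)-3-[4-(benzyloxy)-3-methoxybenzylidene]-4-[2-(ArG)-1,3-dithian-2-yl]-5-[(1R,2S,5R)-menthyloxy]dihydrofuran-2(3H)-one | COc1cc(/C=C2/C(=O)O[C@@H](O[C@@H]3C[C@H](C)CC[C@H]3C(C)C)[C@@H]2C2(SCCCS2)c2ccc(O[C@@H](CO[Si](C)(C)C(C)(C)C)[C@@H](O[Si](C)(C)C(C)(C)C)c3ccc(OCc4ccccc4)c(OC)c3)c(OC)c2)ccc1OCc1ccccc1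
F3 | step 14 | (3R,4R)-3-[4-(benzyloxy)-3-methoxybenzyl]-4-[(S)-hydroxy(ArG)methyl]dihydrofuran-2(3H)-one | COc1cc(C[C@H]2C(=O)OC[C@@H]2[C@H](O)c2ccc(O[C@@H](CO[Si](C)(C)C(C)(C)C)[C@@H](O[Si](C)(C)C(C)(C)C)c3ccc(OCc4ccccc4)c(OC)c3)c(OC)c2)ccc1OCc1ccccc1
F4 | step 14 | (R)-(ArG)[(3R,4R)-4-[4-(benzyloxy)-3-methoxybenzyl]-5-oxotetrahydrofuran-3-yl]methyl 4-nitrobenzoate | COc1cc(C[C@H]2C(=O)OC[C@@H]2[C@@H](OC(=O)c2ccc(cc2)[N+](=O)[O-])c2ccc(O[C@@H](CO[Si](C)(C)C(C)(C)C)[C@@H](O[Si](C)(C)C(C)(C)C)c3ccc(OCc4ccccc4)c(OC)c3)c(OC)c2)ccc1OCc1ccccc1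
F5 | step 16 | (3R,4R)-4-(4-{[(1S,2S)-1,3-bis(TBS-oxy)-1-(4-hydroxy-3-methoxyphenyl)propan-2-yl]oxy}-3-methoxybenzoyl)-3-(4-hydroxy-3-methoxybenzyl)dihydrofuran-2(3H)-one | COc1cc(C[C@H]2C(=O)OC[C@@H]2C(=O)c2ccc(O[C@@H](CO[Si](C)(C)C(C)(C)C)[C@@H](O[Si](C)(C)C(C)(C)C)c3ccc(O)c(OC)c3)c(OC)c2)ccc1O
F6 | step 16 | (3R,4R)-4-(4-{[(1S,2S)-1,3-bis(TBS-oxy)-1-[4-(TBS-oxy)-3-methoxyphenyl]propan-2-yl]oxy}-3-methoxybenzoyl)-3-[4-(TBS-oxy)-3-methoxybenzyl]dihydrofuran-2(3H)-one | COc1cc(C[C@H]2C(=O)OC[C@@H]2C(=O)c2ccc(O[C@@H](CO[Si](C)(C)C(C)(C)C)[C@@H](O[Si](C)(C)C(C)(C)C)c3ccc(O[Si](C)(C)C(C)(C)C)c(OC)c3)c(OC)c2)ccc1O[Si](C)(C)C(C)(C)C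
F7 | step 16 | (3R,4R)-4-[(R)-(4-{[(1S,2S)-1,3-bis(TBS-oxy)-1-[4-(TBS-oxy)-3-methoxyphenyl]propan-2-yl]oxy}-3-methoxyphenyl)(hydroxy)methyl]-3-[4-(TBS-oxy)-3-methoxybenzyl]dihydrofuran-2(3H)-one | COc1cc(C[C@H]2C(=O)OC[C@@H]2[C@@H](O)c2ccc(O[C@@H](CO[Si](C)(C)C(C)(C)C)[C@@H](O[Si](C)(C)C(C)(C)C)c3ccc(O[Si](C)(C)C(C)(C)C)c(OC)c3)c(OC)c2)ccc1O[Si](C)(C)C(C)(C)C
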